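Dissolved gas cannot climb past saturation; the transfer feeds it only while it stands below that level, and the choice of the next run starts from this ceiling.

    gas phase ⇌ dissolved gas, rate k1*(csat - [dissolved gas]) (k1 = 0.42 s⁻¹, csat = 0.36 mM)
    starting material + dissolved gas → target (k2 = 14 L mol⁻¹ s⁻¹)
    starting material → side product (k3 = 0.0045 s⁻¹)
    starting material + protic impurity → quenched substrate (k4 = 230 L mol⁻¹ s⁻¹)
    2 dissolved gas → self-condensation product (k5 = 48 L mol⁻¹ s⁻¹)
    starting material ⇌ dormant form (K6 = 8.0, k6 = 0.031 s⁻¹)

starting material 1.0 mM; gas phase 0.36 mM (held); protic impurity 0.500 mM; time 6.0 min

- two of one species on the left: rate k times its square, two consumed each time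
- at the start none of the gas is dissolved
- run time (flask): 6.0 min

1. the target standing at 6.0 min, as a percentage of the starting material charged
2. concentration of dissolved gas in solution at 3.0 min, in percent of saturation
3. the change that raises the amount of target at 6.0 min, in percent of the starting material charged most ("none" if none brings more than 2 percentage points) (Tuesday's / Thursday's / none)
4. amount of target at 6.0 min, in percent of the starting material charged, after Thursday's

- Tuesday's: doubling the saturation concentration of gas phase, all else as stated
- Thursday's: doubling the transfer coefficient of step 1, all else as stated

The decision is whether to raise the saturation, raise the transfer coefficient, or leave both. The transfer half-time is 1.65 s, far shorter than the run. The transfer constant 0.42 s⁻¹ also far exceeds the draw of the target step at full charge, 0.0140 s⁻¹. So my reckoning balances transfer against self-condensation. That balance puts the dissolved gas at 92.9% of saturation.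

With the gas flat, the target step is pseudo-first-order in free starting material, with constant 0.00468 s⁻¹. The side reaction runs at 0.0045 s⁻¹, about the same. The target share, the part of the free starting material's gas-step and side-step traffic that ends as target, is therefore 51.0%.

Doubling the saturation multiplies the gas level by 1.88, and the target share becomes 66.2%. Doubling the transfer coefficient multiplies it by 1.04. The hand reckoning stops here, since the target itself needs the whole course of the free pool. The next run doubles the saturation, which raises the gas level further than doubling the transfer coefficient does.

The forecast gives 9.5% of target, 92.8% of saturation, Tuesday's as the better change and 10% after Thursday's. It holds that “a faster transfer adds only a few percent”.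

The simulated flask gives 9.83% of target and 92.8% of saturation. The best change is Tuesday's, which gains 6.3 percentage points against 0.58 points for Thursday's, and target after Thursday's stands at 10.4%.

In the flask as charged, target and side product stand at 9.83% and 10.3%, so target holds 48.8% of the two, against the reckoned 51.0%. With the other amounts and the time held, target has moved 5 points at a starting-material charge of 0.474 mM. The neighbour flask, charged with 0.40 mM, lies below that value. Its dissolved gas stands at 92.9% of saturation, and at that level the reckoning again gives 51.0%. The neighbour's target stands at 4.35% and its side product at 4.93%, a target share of 46.9%.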